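**Retrosynthetic overview**

1. The target is taken back (ester removal, BBr3) to a ring A triol that carries rings B–E as their nonamethyl ether; ring A is the only ring constructed, and it is constructed last.
2. The strategy rests on ring A: a benzene-1,3,5-triol whose C2 bears the ether oxygen. C1, C3 and C5 show the alternating oxygen pattern of a folded tri-β-carbonyl chain, with the O-aryl group on the carbon between two carbonyl-derived carbons. Cutting the C3–C4 bond of ring A (retro-Dieckmann) opens it to an aryloxy-substituted tetracarbonyl chain.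
3. The chain comes from C-acylation of dimethyl 3-oxopentanedioate with an aryloxymalonyl half-ester chloride; the aryloxymalonate comes from O-alkylation of the tetramer phenol with dimethyl chloromalonate.
4. The tetramer phenol is assembled from two diaryl ether halves (rings B–C and rings D–E) made by copper-catalysed O-arylation of 2,6-dimethoxyphenols. The ring C hydroxyl is unmasked from a formyl group (Baeyer–Villiger), the halves are joined by a third O-arylation, and the ring B hydroxyl is introduced by sterically controlled C–H borylation/oxidation.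
5. Ring order: B, C, D and E are purchased benzene rings (joined B–C, D–E, then C–D); ring A is formed in the key step.

Key step: step 9

Remark on notation: ring A is the phloroglucinol terminus and rings B, C, D, E follow along the ether chain; Ar is the nonamethylated B–E aryl group bonded through C1 of ring B, 4-{2-[3,5-dimethoxy-4-(3,4,5-trimethoxyphenoxy)phenoxy]-3,5-dimethoxyphenoxy}-3,5-dimethoxyphenyl.

Remark on the chemistry: the target has no stereocentre, so the stereocentres of the half-ester, its chloride and the open chain are carried as racemic or diastereomeric (and enol) mixtures; dimethyl chloromalonate is used instead of the bromo ester to avoid halogen transfer to the electron-rich rings.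

**Route**

Step 1
Reactants: 1 4-bromo-2,6-dimethoxyphenol; 2 5-iodo-1,2,3-trimethoxybenzene
Product: 3 5-(4-bromo-2,6-dimethoxyphenoxy)-1,2,3-trimethoxybenzene (rings D–E bromide)
Conditions: CuI (10 mol %), picolinic acid (20 mol %), K3PO4, DMSO, 80 °C, Ar
Reagents that add atoms: none
Why: Ullmann-type copper-catalysed O-arylation; the aryl iodide should react with the monovalent copper phenoxide far faster than the C–Br bond of 1, which is deactivated by its para-phenoxide, so the hindered phenol is arylated without self-condensation and the bromide is kept for step 4.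

Step 2
Reactants: 4 2,6-dimethoxyphenol; 5 2-bromo-4,6-dimethoxybenzaldehyde
Product: 6 2-(2,6-dimethoxyphenoxy)-4,6-dimethoxybenzaldehyde (rings B–C aldehyde)
Conditions: CuI (10 mol %), picolinic acid (20 mol %), K3PO4, DMSO, 90 °C, Ar
Reagents that add atoms: none
Why: Ullmann-type O-arylation of a 2,6-disubstituted phenoxide with an aryl bromide activated by its ortho-formyl group; the aldehyde has no α-hydrogen and should survive the phosphate base.

Step 3
Reactants: 6 2-(2,6-dimethoxyphenoxy)-4,6-dimethoxybenzaldehyde
Product: 8 2-(2,6-dimethoxyphenoxy)-4,6-dimethoxyphenol, via aryl formate 7 (not isolated)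
Conditions: mCPBA, NaHCO3, CH2Cl2, 0 °C to rt; Na2S2O3 wash; then K2CO3, MeOH, rt
Reagents that add atoms: mCPBA, OOC(=O)c1cccc(Cl)c1
Why: Baeyer–Villiger (Dakin-type) oxidation in which the 2,4,6-trioxygenated aryl group migrates in preference to hydride; mild methanolysis of the formate then unmasks the ring C hydroxyl, while the diaryl ether and methyl ethers are inert.

Step 4
Reactants: 8 2-(2,6-dimethoxyphenoxy)-4,6-dimethoxyphenol; 3 5-(4-bromo-2,6-dimethoxyphenoxy)-1,2,3-trimethoxybenzene
Product: 9 5-{4-[2-(2,6-dimethoxyphenoxy)-4,6-dimethoxyphenoxy]-2,6-dimethoxyphenoxy}-1,2,3-trimethoxybenzene (ArH)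
Conditions: CuI (20 mol %), picolinic acid (40 mol %), K3PO4, DMSO, 105 °C, Ar
Reagents that add atoms: none
Why: Ullmann-type diaryl ether synthesis in the favourable polarity (hindered phenol plus a bromide with two ortho hydrogens); 8 carries no halogen and 3 no free hydroxyl, so only the cross-ether can form.

Step 5
Reactants: 9 ArH
Product: 11 4-{2-[3,5-dimethoxy-4-(3,4,5-trimethoxyphenoxy)phenoxy]-3,5-dimethoxyphenoxy}-3,5-dimethoxyphenol (ArOH), via aryl pinacolboronate 10 (not isolated)
Conditions: [Ir(OMe)(cod)]2 (1.5 mol %), 4,4'-di-tert-butyl-2,2'-bipyridine (3 mol %), B2pin2, THF, 80 °C; then 30% H2O2, aq NaOH, 0 °C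
Reagents that add atoms: hydrogen peroxide, OO
Why: Sterically controlled iridium-catalysed C–H borylation followed by oxidation of the aryl boronate; the para C–H of ring B is the only aromatic C–H of 9 with no ortho substituent (every C–H of rings C, D and E lies between two oxygen substituents), so boron and then hydroxyl should enter there.

Step 6
Reactants: 11 ArOH; 12 dimethyl chloromalonate
Product: 13 dimethyl 2-(ArO)malonate
Conditions: K2CO3, acetone, 50 °C
Reagents that add atoms: none
Why: Williamson-type O-alkylation (SN2 at the malonate carbon) of an unhindered phenoxide, as practised with simple methoxyphenols; the chloro ester and the weak base should limit halogen transfer and over-reaction of the product enolate.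

Step 7
Reactants: 13 dimethyl 2-(ArO)malonate
Product: 14 2-(ArO)-3-methoxy-3-oxopropanoic acid (racemic)
Conditions: KOH (1.05 equiv), THF/H2O, 0 °C; then 1 M HCl, 0 °C
Reagents that add atoms: potassium hydroxide, [K+].[OH-]
Why: Selective monosaponification of a symmetric malonic diester, in which the first-formed carboxylate repels hydroxide from the second ester; the half-acid is kept cold and used at once to avoid decarboxylation, and its new stereocentre is racemic and later destroyed.

Step 8
Reactants: 14 2-(ArO)-3-methoxy-3-oxopropanoic acid; 15 dimethyl 3-oxopentanedioate (dimethyl 1,3-acetonedicarboxylate)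
Product: 17 dimethyl 2-[2-(ArO)-3-methoxy-3-oxopropanoyl]-3-oxopentanedioate (diastereomer/enol mixture), via acid chloride 16 (not isolated)
Conditions: 1-chloro-N,N,2-trimethylprop-1-en-1-amine, CH2Cl2, 0 °C; then 15 (1.5 equiv), MgCl2, pyridine, MeCN, 0 °C to rt; cold dilute HCl work-up
Reagents that add atoms: none
Why: Neutral acid chloride formation with the α-chloroenamine (no HCl and no electrophile able to attack the methoxyarenes), then C-acylation of the magnesium chelate of the β-keto diester under soft enolisation; chelation should direct acylation to carbon and hold the product as its magnesium enolate against a second acylation, and the two new stereocentres are formed unselectively and vanish in step 9.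

Step 9
Reactants: 17 dimethyl 2-[2-(ArO)-3-methoxy-3-oxopropanoyl]-3-oxopentanedioate
Product: 18 dimethyl 2,4,6-trihydroxy-5-(ArO)benzene-1,3-dicarboxylate
Conditions: NaOMe (4 equiv), MeOH, reflux, Ar; then cold 1 M HCl
Reagents that add atoms: none
Why: Methoxide converts 17 into its polyanion; the C4 carbanion of the oxopentanedioate unit (the CH2 between ketone and ester) adds to the methyl ester of the aryloxymalonyl terminus, methoxide is lost, and the resulting cyclohexane-1,3,5-trione, which keeps one hydrogen on each carbon between the carbonyls, enolises three times to the benzene-1,3,5-triol. This is a Dieckmann (intramolecular Claisen) condensation of a poly-β-carbonyl chain, the ring-closing event of the classical malonate/acetonedicarboxylate synthesis of phloroglucinol dicarboxylates. Ring A closes by a 6-exo-trig acyl substitution that forms its C3–C4 bond; no stereocentre is created and the two of 17 disappear on aromatisation. The step needs carbocyclisation through C4 to win over the other Dieckmann mode (the aryloxy-bearing carbon onto the CH2CO2Me ester), over O-cyclisation to 2-pyranones and over retro-Claisen loss of the acyl group. The substrate should secure this because only the desired closure can aromatise: the alternative carbocycle has a quaternary C(OAr)(CO2Me) carbon, pyranones are reopened by methoxide, and retro-Claisen fragments (13 and 15) can recombine, so the reversible paths drain into the aromatic polyanion. No aldol closure competes, since every carbanion–ketone pairing in the chain would give a four-membered ring.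

Step 10
Reactants: 18 dimethyl 2,4,6-trihydroxy-5-(ArO)benzene-1,3-dicarboxylate
Product: 20 2-(ArO)benzene-1,3,5-triol, via diacid 19 (not isolated)
Conditions: 2 M NaOH (degassed), MeOH, reflux, Ar; then HCl to pH 2, 60 °C
Reagents that add atoms: none
Why: Saponification of the two salicylate-type esters followed by decarboxylation of the 2,4,6-trihydroxybenzenecarboxylic acids, which lose CO2 readily through their keto tautomers (β-keto acid decarboxylation) on acidification and warming; oxygen is excluded because ring A is now a free phloroglucinol.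

Step 11
Reactants: 20 2-(ArO)benzene-1,3,5-triol
Product: 21 2-{4-[2-[3,5-dihydroxy-4-(3,4,5-trihydroxyphenoxy)phenoxy]-3,5-dihydroxyphenoxy]-3,5-dihydroxyphenoxy}benzene-1,3,5-triol (target, CNP0227069.0)
Conditions: BBr3 (20 equiv), CH2Cl2, −78 °C to rt, Ar; then MeOH, H2O; reversed-phase purification under Ar
Reagents that add atoms: none
Why: Lewis acid-mediated cleavage of the nine aryl methyl ethers (boron coordination, bromide SN2 at methyl); the diaryl ether C–O bonds have no sp3 carbon and should stay intact, and the ring A hydroxyls are carried as borates until the aqueous quench.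

**Compound list**

1 | 4-bromo-2,6-dimethoxyphenol | COc1cc(Br)cc(OC)c1O | starting material
2 | 5-iodo-1,2,3-trimethoxybenzene | COc1cc(I)cc(OC)c1OC | starting material
3 | 5-(4-bromo-2,6-dimethoxyphenoxy)-1,2,3-trimethoxybenzene | COc1cc(Oc2c(OC)cc(Br)cc2OC)cc(OC)c1OC | intermediate
4 | 2,6-dimethoxyphenol | COc1cccc(OC)c1O | starting material
5 | 2-bromo-4,6-dimethoxybenzaldehyde | COc1cc(Br)c(C=O)c(OC)c1 | starting material
6 | 2-(2,6-dimethoxyphenoxy)-4,6-dimethoxybenzaldehyde | COc1cc(Oc2c(OC)cccc2OC)c(C=O)c(OC)c1 | intermediate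
7 | 2-(2,6-dimethoxyphenoxy)-4,6-dimethoxyphenyl formate | COc1cc(Oc2c(OC)cccc2OC)c(OC=O)c(OC)c1 | intermediate
8 | 2-(2,6-dimethoxyphenoxy)-4,6-dimethoxyphenol | COc1cc(Oc2c(OC)cccc2OC)c(O)c(OC)c1 | intermediate
9 | 5-{4-[2-(2,6-dimethoxyphenoxy)-4,6-dimethoxyphenoxy]-2,6-dimethoxyphenoxy}-1,2,3-trimethoxybenzene (ArH) | COc1cccc(OC)c1Oc1cc(OC)cc(OC)c1Oc1cc(OC)c(Oc2cc(OC)c(OC)c(OC)c2)c(OC)c1 | intermediate
10 | 2-Ar-4,4,5,5-tetramethyl-1,3,2-dioxaborolane (ArBpin, boron para to the ether oxygen of ring B) | CC1(C)OB(OC1(C)C)c1cc(OC)c(Oc2cc(OC)cc(OC)c2Oc2cc(OC)c(Oc3cc(OC)c(OC)c(OC)c3)c(OC)c2)c(OC)c1 | intermediate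
11 | 4-{2-[3,5-dimethoxy-4-(3,4,5-trimethoxyphenoxy)phenoxy]-3,5-dimethoxyphenoxy}-3,5-dimethoxyphenol (ArOH) | Oc1cc(OC)c(Oc2cc(OC)cc(OC)c2Oc2cc(OC)c(Oc3cc(OC)c(OC)c(OC)c3)c(OC)c2)c(OC)c1 | intermediate
12 | dimethyl chloromalonate | COC(=O)C(Cl)C(=O)OC | starting material
13 | dimethyl 2-(ArO)malonate | COC(=O)C(Oc1cc(OC)c(Oc2cc(OC)cc(OC)c2Oc2cc(OC)c(Oc3cc(OC)c(OC)c(OC)c3)c(OC)c2)c(OC)c1)C(=O)OC | intermediate
14 | 2-(ArO)-3-methoxy-3-oxopropanoic acid (racemic) | COC(=O)C(Oc1cc(OC)c(Oc2cc(OC)cc(OC)c2Oc2cc(OC)c(Oc3cc(OC)c(OC)c(OC)c3)c(OC)c2)c(OC)c1)C(=O)O | intermediate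
15 | dimethyl 3-oxopentanedioate (dimethyl 1,3-acetonedicarboxylate) | COC(=O)CC(=O)CC(=O)OC | starting material
16 | methyl 2-(ArO)-3-chloro-3-oxopropanoate (racemic) | COC(=O)C(Oc1cc(OC)c(Oc2cc(OC)cc(OC)c2Oc2cc(OC)c(Oc3cc(OC)c(OC)c(OC)c3)c(OC)c2)c(OC)c1)C(Cl)=O | intermediate
17 | dimethyl 2-[2-(ArO)-3-methoxy-3-oxopropanoyl]-3-oxopentanedioate (mixture of diastereomers and enol tautomers) | COC(=O)CC(=O)C(C(=O)OC)C(=O)C(Oc1cc(OC)c(Oc2cc(OC)cc(OC)c2Oc2cc(OC)c(Oc3cc(OC)c(OC)c(OC)c3)c(OC)c2)c(OC)c1)C(=O)OC | intermediate
18 | dimethyl 2,4,6-trihydroxy-5-(ArO)benzene-1,3-dicarboxylate | COC(=O)c1c(O)c(C(=O)OC)c(O)c(Oc2cc(OC)c(Oc3cc(OC)cc(OC)c3Oc3cc(OC)c(Oc4cc(OC)c(OC)c(OC)c4)c(OC)c3)c(OC)c2)c1O | intermediate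
19 | 2,4,6-trihydroxy-5-(ArO)benzene-1,3-dicarboxylic acid | OC(=O)c1c(O)c(C(=O)O)c(O)c(Oc2cc(OC)c(Oc3cc(OC)cc(OC)c3Oc3cc(OC)c(Oc4cc(OC)c(OC)c(OC)c4)c(OC)c3)c(OC)c2)c1O | intermediate
20 | 2-(ArO)benzene-1,3,5-triol | Oc1cc(O)c(Oc2cc(OC)c(Oc3cc(OC)cc(OC)c3Oc3cc(OC)c(Oc4cc(OC)c(OC)c(OC)c4)c(OC)c3)c(OC)c2)c(O)c1 | intermediate
21 | 2-{4-[2-[3,5-dihydroxy-4-(3,4,5-trihydroxyphenoxy)phenoxy]-3,5-dihydroxyphenoxy]-3,5-dihydroxyphenoxy}benzene-1,3,5-triol | Oc1cc(O)c(Oc2cc(O)c(Oc3cc(O)cc(O)c3Oc3cc(O)c(Oc4cc(O)c(O)c(O)c4)c(O)c3)c(O)c2)c(O)c1 | target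

**Step count**

Total step count: 11. Longest linear sequence: 10 steps (steps 2 to 11, from 4 and 5); step 1 is the only branch.

**Steps most likely to fail**

Step 9 (key cyclisation). The chain may be diverted into the non-aromatisable Dieckmann mode or into 2-pyranones, or be cleaved by retro-Claisen attack of methoxide faster than it closes. The fallback replaces equilibration by regiocontrol built into the substrate. It sets out from 14: the acid is converted to chloride 16 as in step 8 and coupled with di-tert-butyl 3-oxopentanedioate (MgCl2, pyridine) to give di-tert-butyl 2-[2-(ArO)-3-methoxy-3-oxopropanoyl]-3-oxopentanedioate F1. With t-BuOK in THF the single methyl ester is the only acyl acceptor and no nucleophilic alkoxide is present at the start, so the C4 carbanion can only close ring A, giving di-tert-butyl 2,4,6-trihydroxy-5-(ArO)benzene-1,3-dicarboxylate F2. TFA in CH2Cl2 then cleaves both tert-butyl esters and gentle warming decarboxylates diacid 19, which comes back to the route at 20.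

Step 8 (C-acylation). The α-aryloxy malonyl chloride may be lost through ketene dimerisation, O-acylation of the enol, or decarboxylation of the half-acid before activation. The fallback uses no activated acyl species and sets out from diester 13, skipping steps 7 and 8. Compounds 13 and 15 are condensed with NaOMe in MeOH/toluene while methanol is distilled off: a crossed Claisen condensation followed in the same flask by the Dieckmann closure, as in the classical malonate/acetonedicarboxylate phloroglucinol synthesis. Chain 17 is then only a transient, and the sequence comes back to the route at 18; it makes no compound outside the list (F0).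

Step 4 (union of the two halves). Oxidative addition of the electron-rich bromide 3 may be sluggish against the doubly ortho-substituted phenoxide of 8, leaving time for oxidative degradation of the phenol or reduction of the bromide. The fallback activates the electrophile and adds rings D and E one after the other, setting out from 8. Coupling with 4-bromo-2,6-dimethoxybenzaldehyde (CuI, picolinic acid, K3PO4; bromide para to formyl) should give 4-[2-(2,6-dimethoxyphenoxy)-4,6-dimethoxyphenoxy]-2,6-dimethoxybenzaldehyde F3. Baeyer–Villiger oxidation (mCPBA) gives 4-[2-(2,6-dimethoxyphenoxy)-4,6-dimethoxyphenoxy]-2,6-dimethoxyphenyl formate F4, and methanolysis gives 4-[2-(2,6-dimethoxyphenoxy)-4,6-dimethoxyphenoxy]-2,6-dimethoxyphenol F5. This phenol is of the same kind as 1 and is arylated with iodide 2 under the conditions of step 1, which comes back to the route at 9.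

Further compounds
F1 | step 9 | di-tert-butyl 2-[2-(ArO)-3-methoxy-3-oxopropanoyl]-3-oxopentanedioate (mixture of diastereomers and enol tautomers) | CC(C)(C)OC(=O)CC(=O)C(C(=O)OC(C)(C)C)C(=O)C(Oc1cc(OC)c(Oc2cc(OC)cc(OC)c2Oc2cc(OC)c(Oc3cc(OC)c(OC)c(OC)c3)c(OC)c2)c(OC)c1)C(=O)OC
F2 | step 9 | di-tert-butyl 2,4,6-trihydroxy-5-(ArO)benzene-1,3-dicarboxylate | CC(C)(C)OC(=O)c1c(O)c(C(=O)OC(C)(C)C)c(O)c(Oc2cc(OC)c(Oc3cc(OC)cc(OC)c3Oc3cc(OC)c(Oc4cc(OC)c(OC)c(OC)c4)c(OC)c3)c(OC)c2)c1O
F0 | step 8 | none | none
F3 | step 4 | 4-[2-(2,6-dimethoxyphenoxy)-4,6-dimethoxyphenoxy]-2,6-dimethoxybenzaldehyde | O=Cc1c(OC)cc(Oc2c(OC)cc(OC)cc2Oc2c(OC)cccc2OC)cc1OC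
F4 | step 4 | 4-[2-(2,6-dimethoxyphenoxy)-4,6-dimethoxyphenoxy]-2,6-dimethoxyphenyl formate | O=COc1c(OC)cc(Oc2c(OC)cc(OC)cc2Oc2c(OC)cccc2OC)cc1OC
F5 | step 4 | 4-[2-(2,6-dimethoxyphenoxy)-4,6-dimethoxyphenoxy]-2,6-dimethoxyphenol | Oc1c(OC)cc(Oc2c(OC)cc(OC)cc2Oc2c(OC)cccc2OC)cc1OC
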